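Take the ratio of substrate to intermediate at the dusk run's last reading, 1.70. The spring and autumn runs read close to it, so treat the two as one pool, 62.9 % of it substrate. What remains to be asked is how much leaves that pool for target and over-reaction product.

| setting | spring | autumn | dusk | Monday's | Sunday's |
|---|---|---|---|---|---|
| substrate | 0.69 M | 0.69 M | 0.69 M | 0.69 M | 0.69 M |
| partner | 0.724 M | 0.724 M | 0.724 M | 0.724 M | 0.724 M |
| protic impurity | 0.19 M | 0.28 M | 0.35 M | 0.210 M | 0.410 M |
| free catalyst | 34 mM | 34 mM | 34 mM | 34 mM | 34 mM |
| remark | run made earlier | run made earlier | run made earlier |  |  |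
| time |  |  |  | 10 h | 10 h |

| run | time / h | over-reaction product / % | intermediate / % | substrate / % | target / % |
|---|---|---|---|---|---|
| spring | 0.417 | 0.1 | 33.2 | 58.2 | 7.8 |
| spring | 1.33 | 1.0 | 28.6 | 49.7 | 20.8 |
| spring | 2.50 | 0.9 | 24.3 | 42.9 | 30.4 |
| spring | 4.00 | 2.4 | 21.8 | 37.9 | 38.8 |
| spring | 5.00 | 2.2 | 20.6 | 34.6 | 43.6 |
| autumn | 0.417 | 0.8 | 34.0 | 59.4 | 6.8 |
| autumn | 0.833 | 0.4 | 32.2 | 54.6 | 12.7 |
| autumn | 1.33 | 0.6 | 30.9 | 51.9 | 18.5 |
| autumn | 2.50 | 0.9 | 27.1 | 44.5 | 26.8 |
| autumn | 5.00 | 1.5 | 22.7 | 39.1 | 37.0 |
| dusk | 1.00 | 0 | 33.2 | 53.7 | 14.5 |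
| dusk | 2.00 | 0.7 | 29.3 | 49.7 | 20.4 |
| dusk | 3.00 | 2.1 | 26.8 | 45.5 | 25.6 |
| dusk | 4.00 | 0.8 | 26.2 | 42.8 | 28.8 |
| dusk | 5.00 | 0.7 | 24.8 | 42.1 | 33.1 |

(each reading ± 0.5 percentage points)

- what was read earlier has a scatter of 0.5 percentage points, one standard deviation

* which of these there is most of at the end, counted by the substrate in it, Monday's (substrate / intermediate / over-reaction product / target)
* which of these there is most of at the end, counted by the substrate in it, Sunday's (substrate / intermediate / over-reaction product / target)
* the largest of these amounts at the end, in percent of the substrate charged, Monday's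
* the largest of these amounts at the end, in percent of the substrate charged, Sunday's

Suppose each protic impurity destroys one partner. Sunday's flask then keeps 45.5 %: call this the partner budget, partner charged minus protic impurity charged, over substrate charged. Partner becomes the limiting reagent there; Monday's budget is 74.5 %.

Test it. Divide target plus over-reaction product by the budget at 5.00 h: spring gives 0.592, autumn 0.598, dusk 0.624. That is nearly flat, while impurity climbs from 0.19 M to 0.35 M.

Now bracket Sunday's substrate. The pool shrinks with time, so take the estimate for 5.00 h, made with the dusk fraction, as the upper bound: 45.1 %. The bare budget bounds it from below at 34.3 %. Tighten that: let the unburnt budget shrink in the second stretch by the factor of the first. This overshoots, since doubling the time from the spring reading at 2.50 h predicts 0.645 where 0.592 was read. The floor becomes 38.3 %. On Monday's, the same steps with the spring fraction put target plus over-reaction product between 44.1 % and 62.1 %, and substrate under 35.2 %, so that sum lies above substrate: expect target to lead.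

The forecast says target on Monday's at 50 % (46 % to 54 %) and substrate on Sunday's at 41 % (38 % to 44 %), since “the reaction nearly stalls”. Sunday's forecast value lies below 45.1 % and above 38.3 %. Monday's forecast value counts target without over-reaction product, and it lies inside the span reckoned for their sum .

Monday's flask ends with target in the lead at 49.4 %. Sunday's flask ends with substrate in the lead at 40.1 %.

    substrate + free catalyst ⇌ free catalyst + intermediate (K = 0.595, k = 3.24 M⁻¹ min⁻¹)
    partner + free catalyst + intermediate → free catalyst + target (k = 0.564 M⁻² min⁻¹)
    partner + target → over-reaction product (k = 0.00104 M⁻¹ min⁻¹)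
    free catalyst → spent catalyst (k = 0.00106 min⁻¹)
    partner + protic impurity → quenched reagent (k = 0.224 M⁻¹ min⁻¹)

Sunday's target and over-reaction product reach 36.2 % against a budget of 45.5 %. Carry the budget to the neighbour, Sunday's flask with 0.10 M of protic impurity: it is 90.4 %. With the spring fraction, substrate falls between 15.5 % and 29.2 %. That flask ends with substrate at 23.9 % and target at 55.4 %.

The readings stem from a simulated flask from invented constants; scatter was added.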